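**Retrosynthetic overview**
- The target is reached from the racemic 3-arylphthalide by three operations: reductive opening of the lactone C3–O bond, reduction of the freed acid to CH2OH, and cleavage of three methyl ethers.
- The 3-arylphthalide is cut at the bond between the lactone CH and C1' of ring B. This gives 3-bromo-2-formyl-4,5-dimethoxybenzoic acid (reacting as its 3-hydroxyphthalide) and 2-bromo-6-methoxyphenol; the lactone is the only ring formed.
- Feature used: the bridging CH2 sits on C6 of ring A, next to C1 that carries CH2OH, and on C1' of ring B, para to the C4' hydroxyl. The two neighbouring one-carbon arms of ring A are therefore the CHO and COOH of a 2-formylbenzoic acid, and ring B is a phenol alkylated para to OH.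
- The formyl acid comes from 2-bromoisovanillin: iodination para to the phenol OH, O-methylation, then hydroxycarbonylation of the C–I bond only.

Key step: step 4

Remark: the 2-formylbenzoic acid is drawn in its open form; it is expected to exist largely as the 3-hydroxyphthalide ring tautomer, which is listed as a non-isolated intermediate of the key step.

**Step 1**
Reactants: 1 2-bromo-3-hydroxy-4-methoxybenzaldehyde (2-bromoisovanillin)
Product: 2 2-bromo-3-hydroxy-6-iodo-4-methoxybenzaldehyde
Conditions: NIS (1.05 equiv), CF3CO2H (cat.), MeCN, 0 °C to rt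
Reagents that add atoms: N-iodosuccinimide, O=C1CCC(=O)N1I
Why: Electrophilic aromatic iodination: both carbons ortho to the phenol OH (C2 with bromine, C4 with methoxy) are occupied, so the hydroxyl directs iodine to its para carbon C6, the position at which veratraldehyde-type rings are halogenated, while C5 is activated only by the ortho methoxy group.

**Step 2**
Reactants: 2 2-bromo-3-hydroxy-6-iodo-4-methoxybenzaldehyde
Product: 3 2-bromo-6-iodo-3,4-dimethoxybenzaldehyde
Conditions: MeI, K2CO3, DMF, rt
Reagents that add atoms: iodomethane, CI
Why: Williamson ether synthesis: the phenoxide formed with K2CO3 is methylated by MeI in an SN2 reaction, and the aldehyde and both aryl halides are inert under these conditions.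

**Step 3**
Reactants: 3 2-bromo-6-iodo-3,4-dimethoxybenzaldehyde
Product: 4 3-bromo-2-formyl-4,5-dimethoxybenzoic acid
Conditions: Pd(OAc)2 (5 mol %), PPh3 (10 mol %), CO (1 atm), K2CO3, DMF/H2O 4:1, 60 °C; acidic work-up
Reagents that add atoms: carbon monoxide, [C-]#[O+]; water, O
Why: Palladium-catalysed hydroxycarbonylation of an aryl iodide: zerovalent palladium formed in the flask inserts into the C-I bond far faster than into the more hindered C-Br bond at 60 °C, CO insertion gives an acylpalladium species, and water (or the hydrate of the neighbouring aldehyde) cleaves it to the acid.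

**Step 4**
Reactants: 4 3-bromo-2-formyl-4,5-dimethoxybenzoic acid; 5 2-bromo-6-methoxyphenol (1.05 equiv)
Product: 7 racemic 4-bromo-3-(3-bromo-4-hydroxy-5-methoxyphenyl)-5,6-dimethoxyisobenzofuran-1(3H)-one, via 4-bromo-3-hydroxy-5,6-dimethoxyphthalide 6 (not isolated)
Conditions: MeSO3H (neat), rt
Reagents that add atoms: none
Why: Friedel-Crafts hydroxyalkylation of a phenol by a 2-formylbenzoic acid, the known acid-mediated route from 3-hydroxyphthalides to 3-arylphthalides: 4 equilibrates with its ring tautomer 6, which on protonation loses water to a phthalidyl cation that the C6 methoxy group (para to C3a) stabilises, and the carbon para to the hydroxyl of 5 attacks it before loss of a proton restores ring B. The five-membered lactone, the only ring made, is already closed in 6 by addition of the carboxyl OH to the formyl carbon; should the open acid react first, the carboxyl oxygen captures the diarylmethyl cation in a 5-exo closure, so either path ends in 7. The new stereocentre C3 has no controlling element and forms as a racemate, which is acceptable because step 5 turns this carbon into a CH2 group. The selectivity needed is attack through the carbon para to the phenol OH: the free hydroxyl is the stronger donor, and the only other activated site, para to the methoxy group, lies next to bromine. About one equivalent of 5 at room temperature should hold back a second arylation by re-ionisation of the lactone, and keeping the benzoic carbon at the acid oxidation level means that no acid-labile benzylic alcohol is present.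

**Step 5**
Reactants: 7 racemic 4-bromo-3-(3-bromo-4-hydroxy-5-methoxyphenyl)-5,6-dimethoxyisobenzofuran-1(3H)-one
Product: 8 3-bromo-2-(3-bromo-4-hydroxy-5-methoxybenzyl)-4,5-dimethoxybenzoic acid
Conditions: Et3SiH (3 equiv), CF3CO2H, 50 °C
Reagents that add atoms: none
Why: Ionic hydrogenation: the protonated lactone ionises at the doubly benzylic C3-O bond to a diarylmethyl cation stabilised by the para hydroxyl of ring B, Et3SiH delivers hydride to it, the racemic stereocentre becomes the bridging CH2, and the aryl bromides and methyl ethers do not react.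

**Step 6**
Reactants: 8 3-bromo-2-(3-bromo-4-hydroxy-5-methoxybenzyl)-4,5-dimethoxybenzoic acid
Product: 9 [3-bromo-2-(3-bromo-4-hydroxy-5-methoxybenzyl)-4,5-dimethoxyphenyl]methanol
Conditions: BH3·THF (4 equiv), THF, 0 °C to rt; aqueous work-up
Reagents that add atoms: none
Why: Borane reduction of a carboxylic acid through its acyloxyborane: BH3 reduces the acid to the primary alcohol without touching aryl bromides or methyl ethers, and the phenol is only converted into a borate that the work-up hydrolyses.

**Step 7**
Reactants: 9 [3-bromo-2-(3-bromo-4-hydroxy-5-methoxybenzyl)-4,5-dimethoxyphenyl]methanol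
Product: 11 5-hydroxyisoavrainvilleol (3-bromo-4-(3-bromo-4,5-dihydroxybenzyl)-5-(hydroxymethyl)benzene-1,2-diol), via tetraphenol benzylic bromide 10 (not isolated)
Conditions: BBr3 (6 equiv), CH2Cl2, −78 °C to rt; then acetone/H2O 1:1 (dilute), rt
Reagents that add atoms: water, O; boron tribromide, BrB(Br)Br (supplies only the benzylic bromine of 10, which is lost again on hydrolysis)
Why: Lewis acid ether cleavage with BBr3 followed by SN1 hydrolysis: the three methyl ethers are cleaved through their oxonium bromides, the benzylic alcohol is expected to become the bromide 10 while the ring oxygens are held as electron-poor borates, and on aqueous quench the para-hydroxybenzyl bromide is hydrolysed by water to the alcohol of 11.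

**Compound list**
1 | 2-bromo-3-hydroxy-4-methoxybenzaldehyde (2-bromoisovanillin) | O=Cc1ccc(OC)c(O)c1Br | starting material
2 | 2-bromo-3-hydroxy-6-iodo-4-methoxybenzaldehyde | O=Cc1c(Br)c(O)c(OC)cc1I | intermediate
3 | 2-bromo-6-iodo-3,4-dimethoxybenzaldehyde | O=Cc1c(Br)c(OC)c(OC)cc1I | intermediate
4 | 3-bromo-2-formyl-4,5-dimethoxybenzoic acid | O=Cc1c(Br)c(OC)c(OC)cc1C(=O)O | intermediate
5 | 2-bromo-6-methoxyphenol | COc1cccc(Br)c1O | starting material
6 | racemic 4-bromo-3-hydroxy-5,6-dimethoxyisobenzofuran-1(3H)-one (ring tautomer of 4, not isolated) | O=C1OC(O)c2c(Br)c(OC)c(OC)cc21 | intermediate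
7 | racemic 4-bromo-3-(3-bromo-4-hydroxy-5-methoxyphenyl)-5,6-dimethoxyisobenzofuran-1(3H)-one | O=C1OC(c2cc(OC)c(O)c(Br)c2)c2c(Br)c(OC)c(OC)cc21 | intermediate
8 | 3-bromo-2-(3-bromo-4-hydroxy-5-methoxybenzyl)-4,5-dimethoxybenzoic acid | O=C(O)c1cc(OC)c(OC)c(Br)c1Cc1cc(OC)c(O)c(Br)c1 | intermediate
9 | [3-bromo-2-(3-bromo-4-hydroxy-5-methoxybenzyl)-4,5-dimethoxyphenyl]methanol | OCc1cc(OC)c(OC)c(Br)c1Cc1cc(OC)c(O)c(Br)c1 | intermediate
10 | 3-bromo-4-(3-bromo-4,5-dihydroxybenzyl)-5-(bromomethyl)benzene-1,2-diol (not isolated) | BrCc1cc(O)c(O)c(Br)c1Cc1cc(O)c(O)c(Br)c1 | intermediate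
11 | 5-hydroxyisoavrainvilleol, 3-bromo-4-(3-bromo-4,5-dihydroxybenzyl)-5-(hydroxymethyl)benzene-1,2-diol (achiral) | OCc1cc(O)c(O)c(Br)c1Cc1cc(O)c(O)c(Br)c1 | target

**Step count**
Total: 7 steps. Longest linear sequence: 7 steps (1 to 11); phenol 5 is purchased and enters at step 4.

**Steps most likely to fail**

1. Step 4 (key step). The phenol may attack through the carbon para to its methoxy group, or the lactone may re-ionise in the strong acid and take up a second phenol. The fallback fixes the bonding site with an aryl-metal reagent. It sets out from 4 and 5 and comes back at 7. Acid 4 is esterified (MeI, K2CO3, DMF) to methyl 3-bromo-2-formyl-4,5-dimethoxybenzoate F1. Phenol 5 is iodinated para to OH (NIS, MeCN) to 2-bromo-4-iodo-6-methoxyphenol F2 and protected (MOMCl, iPr2NEt, CH2Cl2) as 1-bromo-5-iodo-3-methoxy-2-(methoxymethoxy)benzene F3. Iodine-magnesium exchange (iPrMgCl·LiCl, THF, −20 °C), which leaves the bromide alone, should give [3-bromo-5-methoxy-4-(methoxymethoxy)phenyl]magnesium chloride F4. Its addition to the aldehyde of F1, followed by lactonisation of the alkoxide onto the ester, should give racemic 4-bromo-3-[3-bromo-5-methoxy-4-(methoxymethoxy)phenyl]-5,6-dimethoxyisobenzofuran-1(3H)-one F5. HCl in MeOH then removes the MOM group to give 7.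

2. Step 7. The benzylic bromide, or the product alcohol, may ionise to a quinone-methide-type cation that alkylates the catechol rings of other molecules, so oligomers form in place of the alcohol. The fallback demethylates before any benzylic leaving group exists. It sets out from 8 and comes back at 11. Acid 8 is treated with BBr3 (CH2Cl2, −78 °C to rt) to give 3-bromo-2-(3-bromo-4,5-dihydroxybenzyl)-4,5-dihydroxybenzoic acid F6. Its carboxyl group is then reduced with excess BH3·THF in the presence of B(OMe)3 (THF, rt) under non-acidic conditions to give 11.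

3. Step 3. Palladium hydride formed from CO and water may replace iodine by hydrogen, or insertion into the C–Br bond may compete, so the carboxyl group is lost or placed twice. The fallback uses halogen-metal exchange in place of catalysis. It sets out from 3 and comes back at 4. Aldehyde 3 is converted (HC(OMe)3, TsOH cat., MeOH) into 3-bromo-2-(dimethoxymethyl)-1-iodo-4,5-dimethoxybenzene F7. Selective iodine-magnesium exchange (iPrMgCl·LiCl, THF, −20 °C) should give [3-bromo-2-(dimethoxymethyl)-4,5-dimethoxyphenyl]magnesium chloride F8. Quenching with CO2 gives 3-bromo-2-(dimethoxymethyl)-4,5-dimethoxybenzoic acid F9, and aqueous HCl in the work-up hydrolyses the acetal to 4.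

**Further compounds**
F1 | step 4 | methyl 3-bromo-2-formyl-4,5-dimethoxybenzoate | COC(=O)c1cc(OC)c(OC)c(Br)c1C=O
F2 | step 4 | 2-bromo-4-iodo-6-methoxyphenol | COc1cc(I)cc(Br)c1O
F3 | step 4 | 1-bromo-5-iodo-3-methoxy-2-(methoxymethoxy)benzene | COCOc1c(Br)cc(I)cc1OC
F4 | step 4 | [3-bromo-5-methoxy-4-(methoxymethoxy)phenyl]magnesium chloride | COCOc1c(Br)cc([Mg]Cl)cc1OC
F5 | step 4 | racemic 4-bromo-3-[3-bromo-5-methoxy-4-(methoxymethoxy)phenyl]-5,6-dimethoxyisobenzofuran-1(3H)-one | O=C1OC(c2cc(OC)c(OCOC)c(Br)c2)c2c(Br)c(OC)c(OC)cc21
F6 | step 7 | 3-bromo-2-(3-bromo-4,5-dihydroxybenzyl)-4,5-dihydroxybenzoic acid | O=C(O)c1cc(O)c(O)c(Br)c1Cc1cc(O)c(O)c(Br)c1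
F7 | step 3 | 3-bromo-2-(dimethoxymethyl)-1-iodo-4,5-dimethoxybenzene | COC(OC)c1c(I)cc(OC)c(OC)c1Br
F8 | step 3 | [3-bromo-2-(dimethoxymethyl)-4,5-dimethoxyphenyl]magnesium chloride | COC(OC)c1c([Mg]Cl)cc(OC)c(OC)c1Br
F9 | step 3 | 3-bromo-2-(dimethoxymethyl)-4,5-dimethoxybenzoic acid | COC(OC)c1c(Br)c(OC)c(OC)cc1C(=O)O
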